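You charge 1.05 equiv of reagent into a flask whose substrates could take 2.50, so reagent is the limiting reagent.

    starting material + reagent → target (k1 = 0.739 M⁻¹ h⁻¹)
    second substrate + reagent → second product (k2 = 3.42 M⁻¹ h⁻¹)
    third substrate + reagent → third product (k3 = 2.13 M⁻¹ h⁻¹)
    starting material → decomposition product (k4 = 4.03 × 10⁻⁵ h⁻¹)
    target → over-reaction product (k5 = 0.00838 h⁻¹)

- west: starting material 0.50 M; reagent 1.05 equiv; second substrate 0.500 equiv; third substrate 1.00 equiv; time 120 h
- north-east: starting material 0.50 M; reagent 1.05 equiv; second substrate 0.500 equiv; third substrate 1.00 equiv; time 40 h

- which of the two there is more of at the end, west (target / over-reaction product)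
- which of the two there is more of at the end, north-east (target / over-reaction product)
- target at the end, in percent of the starting material charged, west
- target at the end, in percent of the starting material charged, north-east

**Bench rule.** The rule of thumb says that reagent goes to the fastest substrate first. Since 3.42 M⁻¹ h⁻¹ beats 2.13 M⁻¹ h⁻¹, the rule gives second substrate its 0.500 equiv, third substrate the remaining 0.550, and starting material nothing.

**Its border.** That rule needs rate constants far apart, but 2.13 M⁻¹ h⁻¹ and 0.739 M⁻¹ h⁻¹ stand at a ratio of 2.88. So starting material competes, and its share is the correction you have to compute.

**Shared exposure.** Leaving decomposition aside, each substrate loses ln c at the rate k·c(reagent), so all three see one integral and each survives as exp(−k × that integral). Try 1170 M·s, the value that leaves half of third substrate, as the reagent exposure, the time integral of c(reagent). Second substrate then takes 0.335, third substrate 0.500 and starting material 0.214. Together that is 1.05 against 1.05 equiv charged, so the trial stands, and I reckon that 21.4 % of the starting material becomes target.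

**My reckoning.** With reagent as charged in north-east, starting material has a half-life of 1.8 h by its reaction with reagent, while target has a half-life of 83 h by its passing into over-reaction product, so I let target form at once and then decay. That gives 7.82 % in west, with over-reaction product ahead, and 15.3 % in north-east, with target ahead.

**The forecast.** It says over-reaction product and 7.9 % for west, target and 15.4 % for north-east, both yields slightly above mine. Its ground: “The two faster substrates take most of the reagent within a few hours”.

**The result.** West ends with 7.87 % target and 13.5 % over-reaction product, north-east with 15.4 % and 6.00 %. Over-reaction product leads in west, which ran 120 h, longer than the target half-life, and target leads in north-east, which ran 40 h, shorter than it.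

**Second flask.** Take north-east with 2.00 equiv of second substrate. An exposure of 469 M·s balances the charge at 1.05, so I reckon that 9.17 % of the starting material becomes target and 6.56 % stands at the end of this flask. The computed value is 6.56 %.

Its constants are assumed.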